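## Structural features

The target is a flavanone: a phloroglucinol-type benzene ring A is fused to a dihydropyran-4-one ring C (O1, C2, C3, C4, C4a, C8a), and a 4-hydroxy-3-methoxyphenyl ring B sits on C2. Ring A carries free hydroxyls at C5 and C7 and a 3-methylbut-2-enyl (prenyl) chain at C8, the carbon between C7 and the oxygen-bearing C8a. C2 is the only stereocentre, (S), so no neighbouring centre can relay or repair its configuration. C2 is fragile in two ways: it is β to the C4 carbonyl, so base opens ring C by a retro-oxa-Michael reaction, and it is a benzylic C–O carbon para to an oxygen donor on ring B, so acid or activation invites ionisation. The prenyl alkene is the second fragile group (cyclisation onto the C7 hydroxyl in strong acid, saturation on hydrogenation), which excludes benzyl ethers and harsh Lewis acids. The real difficulties are to decide which of the two oxygens ortho to C4a becomes O1, since this alone separates the 8-prenyl from the 6-prenyl isomer, and to set and keep C2. The route exploits the 1,3-relationship between the aryl ketone carbon C4 (on C4a of ring A) and the oxygenated benzylic carbon C2: C4 becomes a masked acyl anion (a 2-aryl-1,3-dithiane) and C2–C3 a terminal aryl oxirane, so C3–C4 forms by attack on the CH2 carbon while the C2–O bond passes unchanged into a carbinol that later gives O1–C2 by inversion.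

## Logic of the disconnections

20 goes back to 19 by cutting three oxygen–protecting-group bonds: the two O–CH2 acetal bonds at O5 and O7 and the O–acyl bond at O4'. Free phenols would be acidic and nucleophilic in every earlier step, and a free 4'-hydroxyl would make C2 labile. The gain is that all earlier chemistry runs on a neutral, fully masked substrate. The demand is one acidic methanolysis mild enough for the prenyl alkene.

19 goes back to 18 by replacing the C4 carbonyl with two C–S bonds of a 1,3-dithiane. A β-aryloxy ketone must not meet base or Mitsunobu reagents, and the thioacetal is the form in which C4 was a nucleophile. The demand is a neutral hydrolysis that spares the acetals, the acetate and the alkene.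

18 goes back to 17 by cutting O1–C2, the only carbon–heteroatom bond of ring C. This turns ring C and its stereocentre into an open-chain secondary benzylic alcohol of opposite spatial sense next to a phenol. The forward step must be a clean SN2 inversion at a benzylic carbon. Two conditions follow: the ring-B oxygen para to that carbon must be an acceptor and not a donor, and the phenol beside the prenyl chain must be the only free phenol of ring A.

17 goes back to 16 by cutting the O4'–acyl bond, and 16 to 15 by cutting two O–allyl bonds. An ether donor para to the carbinol would let the activated alcohol ionise in the closure, while an ester could not survive the organolithium of the coupling. The ring-B oxygen is therefore an allyl ether during the coupling and an acetate during the closure. One palladium operation frees both that oxygen and the future O1. The demand is selective acylation of the unhindered ring-B phenol over the buried ring-A phenol and the secondary alcohol.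

15 goes back through 14 to 7 and 13 by cutting C3–C4. This is the strategic cut: it divides the molecule into a ring-A fragment and a ring-B fragment of similar size and places the stereocentre in a small oxirane. The forward step needs deprotonation at the thioacetal carbon only, and attack at the CH2 and not the benzylic carbon of the oxirane.

7 goes back to 5 and 6 by cutting two C–S bonds, and 5 to 4 by cutting the O–allyl bond. The allyl group marks the oxygen next to prenyl. A strong Lewis acid with a thiol, the usual way to make a dithiane, is also a standard way to cleave methoxymethyl ethers, so the forward thioacetalisation needs a mild oxophilic catalyst.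

4 goes back to 3 by cutting two O–CH2 acetal bonds, and 3 to 1 and 2 by cutting the C8–CH2 bond of the prenyl chain. The symmetry of 1 makes the site of C-alkylation unambiguous. The demand falls on the bis-protection, which must leave free the hydroxyl that is both chelated to the formyl group and flanked by prenyl.

13 goes back through 12 to 11 by cutting the oxirane C–O bond at CH2 and the carbinol C–H bond, which reduces the stereocentre to an enantioselective ketone reduction. 11 goes back through 10 to 9 by cutting C–Cl, and 9 to 8 by cutting the O–allyl bond. The chlorination must be regiochemically unambiguous and must not chlorinate the electron-rich ring.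

## Other disconnections considered

Alternative 1: The cut is C2–C3, made inside ring C while O1–C2 stays intact. A chiral Brønsted acid would ionise the acetal C2–O3 bond of the cyclic enol acetal A1, a 2-aryl-4-methylene-4H-1,3-benzodioxine carrying three silyl ethers and the prenyl chain. The enol and the aryl-stabilised oxocarbenium ion would then recombine through carbon to give the silylated flavanone A2. One step would form C2–C3, close ring C, reveal the C4 carbonyl and set C2.
- In its favour: there is no thioacetal to unmask, no stoichiometric phosphine or azo reagent, and the source of chirality is catalytic. The final fluoride desilylation is kinder to the prenyl alkene than the acidic methanolysis of step 13. On that point and on step count (roughly half the operations) this alternative is the better plan.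
- Against it here: the enantio-determining event is the collapse of an ion pair whose cation is a 4-silyloxy-3-methoxybenzylidene oxocarbenium ion, which is long-lived and loosely bound to the chiral anion. An enantioselective oxygen version of this rearrangement for such partners is not an established transformation. The same acid can re-ionise O1–C2 of A2 and erode the selectivity. A1 is an acid-labile enol acetal that requires methylenation of an ester carbonyl beside three aryl silyl ethers.
- Comparison: the question of which ortho oxygen of ring A becomes O1 is only moved to the construction of A1, so the two plans are equal there. The chosen plan separates the tasks: the stereocentre comes from a well-precedented ketone reduction, the C–C bond from an SN2 reaction that does not touch it, and the ring from a stereospecific substitution. It pays with more steps and protecting-group traffic.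

Alternative 2: The cut is O1–C2, made between two molecules before ring C exists; C4–C4a is left for later. The sodium phenoxide of A3 (3,5-bis(methoxymethoxy)-2-prenylphenol) would attack the aryl-bearing terminus of the allyl–iridium complex formed from the cinnamyl carbonate A4 with [Ir(cod)Cl]2 and a chiral phosphoramidite. The product would be the branched (S)-ether A5.
- In its favour: this etherification is an established, branched-selective and enantioselective reaction class. O1–C2 forms without activating a benzylic alcohol, so the ionisation problem that forces the acetate switch in the chosen plan does not arise; on this point the alternative is the better. It is equally convergent, and the later ring closure can only reach the carbon ortho to O1.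
- Against it here: an ortho-substituted phenoxide with an electron-rich cinnamyl partner is the combination most prone to reversible ionisation of the branched ether and drift to the linear isomer. A3 needs one of two equivalent ortho hydroxyls of a prenylphloroglucinol left free, which is a statistical and not a directed differentiation. After the key step the vinyl group still needs anti-Markovnikov hydroboration beside the prenyl alkene, oxidation to the acid level, and a Friedel–Crafts closure. That closure is acidic and threatens the methoxymethyl ethers, the prenyl group and the benzylic aryl ether at C2.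
- Comparison: step economy is about equal. Both plans form O1–C2 by substitution, the alternative under catalyst control with net retention at a π-allyl, the chosen plan under substrate control with inversion. The chosen plan avoids the late acidic C–C bond formation.

Alternative 3: The cut is C2–C1', the bond between ring C and ring B. The boronic acid A7 would transmetalate to a rhodium hydroxide complex ([Rh(OH)(cod)]2 with a chiral bisphosphine). The aryl–rhodium species would add across C2=C3 of the chromone A6 from the ligand-selected face, and protonation of the rhodium enolate would release the flavanone A8.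
- In its favour: ring A, ring C, the prenyl chain and all protecting groups are in place before the stereocentre is made. Conjugate arylation of chromones is a known route to 2-arylchromanones, and one catalytic step sets C2. The sequence is the shortest of the four (about eight or nine operations against thirteen), so on step economy and convergence this alternative is clearly the better.
- Against it here: chromones are vinylogous esters and poor acceptors, and a 5-alkoxy group lowers reactivity further. The rhodium enolate can expel the ring oxygen (β-oxygen elimination), which opens ring C and costs material and enantiopurity. The electron-rich boronic acid is prone to protodeboronation in the aqueous basic medium.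
- Comparison: the prenyl regiochemistry rests on the same selective bis-protection of a 3-prenyl-2,4,6-trihydroxyaryl carbonyl compound, and A8 is deprotected by the same acidic operation as in step 13; the plans are equal on both. The alternative relies on catalyst-controlled facial selectivity at a flat, unusually substituted enone. The chosen plan takes C2 from a ketone reduction and two stereospecific substitutions and exposes no β-aryloxy ketone to base or a metal enolate. It is preferred for predictability with this 5,7-dioxygenated 8-prenyl pattern, not for economy.

Key step: step 8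

Assumption: the transfer hydrogenation of step 7 is taken to follow the usual sense of TsDPEN catalysts, under which the (R,R)-ligand leads to the (S)-chlorohydrin; if the sense were opposite, the (S,S)-catalyst would be used.

Remark: the descriptor changes from (S) in 13 to (R) in 15 with no change at the stereocentre, because the CH2 group loses its oxygen and falls below the aryl group in priority; the inversion of step 11 then gives (2S).

## Route

Step 1
Reactants: 1 2,4,6-trihydroxybenzaldehyde; 2 prenyl bromide (1-bromo-3-methylbut-2-ene)
Product: 3 2,4,6-trihydroxy-3-(3-methylbut-2-enyl)benzaldehyde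
Conditions: 2 (1.0 equiv), DBU (1.1 equiv), THF, 0 °C → rt
Reagents that add atoms: none
Why: Aromatic C-alkylation of the ambident phenoxide of an acylphloroglucinol by an allylic bromide; C3 and C5 are equivalent by symmetry, so mono-C-prenylation can give only one constitution, and limiting 2 to one equivalent should hold back bis- and O-prenylation, which are removed by chromatography.

Step 2
Reactants: 3 2,4,6-trihydroxy-3-(3-methylbut-2-enyl)benzaldehyde
Product: 4 2-hydroxy-4,6-bis(methoxymethoxy)-3-(3-methylbut-2-enyl)benzaldehyde
Conditions: MOMCl (2.2 equiv), i-Pr2NEt (3 equiv), CH2Cl2, 0 °C → rt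
Reagents that add atoms: chloromethyl methyl ether, COCCl
Why: O-Alkylation of phenols with an α-chloro ether (Williamson-type acetal formation); the non-chelated 4-OH and the unhindered 6-OH should react, while the 2-OH, hydrogen-bonded to the formyl oxygen and flanked by the prenyl chain, stays free, which fixes the oxygen that later becomes O1.

Step 3
Reactants: 4 2-hydroxy-4,6-bis(methoxymethoxy)-3-(3-methylbut-2-enyl)benzaldehyde
Product: 5 2-(allyloxy)-4,6-bis(methoxymethoxy)-3-(3-methylbut-2-enyl)benzaldehyde
Conditions: allyl bromide (1.5 equiv), K2CO3 (2 equiv), DMF, 50 °C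
Reagents that add atoms: allyl bromide, C=CCBr
Why: Williamson ether synthesis; in DMF the chelate is broken and the only free phenoxide is O-allylated, far below the temperature at which an aryl allyl ether would rearrange.

Step 4
Reactants: 5 2-(allyloxy)-4,6-bis(methoxymethoxy)-3-(3-methylbut-2-enyl)benzaldehyde; 6 propane-1,3-dithiol
Product: 7 2-[2-(allyloxy)-4,6-bis(methoxymethoxy)-3-(3-methylbut-2-enyl)phenyl]-1,3-dithiane
Conditions: 6 (1.2 equiv), Hf(OTf)4 (1 mol%), CH2Cl2, 0 °C → rt, argon
Reagents that add atoms: none
Why: Lewis-acid-catalysed thioacetalisation; the carbonyl oxygen of a 2,4,6-trioxygenated benzaldehyde is the most basic site and the derived thionium ion is strongly stabilised, so a catalytic oxophilic triflate should close the dithiane without the stoichiometric strong Lewis acid that, with a thiol, would cleave the methoxymethyl ethers or protonate the alkenes.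

Step 5
Reactants: 8 acetovanillone (1-(4-hydroxy-3-methoxyphenyl)ethanone)
Product: 9 1-[4-(allyloxy)-3-methoxyphenyl]ethanone
Conditions: allyl bromide (1.2 equiv), K2CO3 (1.5 equiv), acetone, reflux
Reagents that add atoms: allyl bromide, C=CCBr
Why: Williamson ether synthesis at the only acidic site; the allyl ether is inert to the enolate, hydride and organolithium chemistry that follows and leaves later in the same operation as the allyl group on ring A.

Step 6
Reactants: 9 1-[4-(allyloxy)-3-methoxyphenyl]ethanone
Product: 11 2-chloro-1-[4-(allyloxy)-3-methoxyphenyl]ethanone, via trimethylsilyl enol ether 10 (not isolated)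
Conditions: LDA (1.1 equiv), TMSCl (1.2 equiv), THF, −78 → 0 °C; volatiles removed; then NCS (1.05 equiv), THF, 0 °C → rt
Reagents that add atoms: N-chlorosuccinimide, O=C1CCC(=O)N1Cl; chlorotrimethylsilane, C[Si](C)(C)Cl (its silyl group is carried by 10 only)
Why: Kinetic enolisation of the only enolisable position with in situ O-silylation, then electrophilic α-chlorination of the silyl enol ether 10 by NCS; this avoids acid and ring chlorination of the electron-rich arene, and the stoichiometric enol ether limits the reaction to monochlorination.

Step 7
Reactants: 11 2-chloro-1-[4-(allyloxy)-3-methoxyphenyl]ethanone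
Product: 13 (S)-2-[4-(allyloxy)-3-methoxyphenyl]oxirane, via (S)-chlorohydrin 12 (not isolated)
Conditions: Cp*RhCl[(R,R)-TsDPEN] (0.5 mol%), HCO2H/Et3N (5:2), EtOAc, rt; then 2 M NaOH (aq.), i-PrOH, 0 °C → rt
Reagents that add atoms: none
Why: Asymmetric transfer hydrogenation of an α-chloro aryl ketone (Noyori-type bifunctional hydride transfer): with the (R,R)-ligand the hydride should reach the carbonyl face that gives the (S)-chlorohydrin 12, the same spatial sense as the (R)-alcohols from aryl methyl ketones (CH2Cl outranks aryl); base then closes the oxirane by intramolecular Williamson displacement at CH2, which leaves the stereocentre untouched.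

Step 8
Reactants: 7 2-[2-(allyloxy)-4,6-bis(methoxymethoxy)-3-(3-methylbut-2-enyl)phenyl]-1,3-dithiane; 13 (S)-2-[4-(allyloxy)-3-methoxyphenyl]oxirane
Product: 15 (1R)-1-[4-(allyloxy)-3-methoxyphenyl]-2-{2-[2-(allyloxy)-4,6-bis(methoxymethoxy)-3-(3-methylbut-2-enyl)phenyl]-1,3-dithian-2-yl}ethanol, via 2-lithio-1,3-dithiane 14 (not isolated)
Conditions: 7 (1.2 equiv), n-BuLi (1.15 equiv), THF, −40 → −20 °C, 1 h; then 13 (1.0 equiv), DMPU (2 equiv), −40 → 0 °C; NH4Cl (aq.)
Reagents that add atoms: none
Why: n-BuLi removes the C2–H of the dithiane, the most acidic C–H in 7 (two sulfur atoms, lithium held by the ortho oxygens), to give the carbanion 14, which opens the oxirane of 13 by SN2 attack at the CH2 carbon; this forms C3–C4 and a lithium alkoxide that is protonated on work-up. The closest known reaction type is the Corey–Seebach umpolung alkylation of 2-aryl-2-lithio-1,3-dithianes with terminal epoxides. No ring is closed and no stereocentre is created: the benzylic C–O bond of 13 is not involved, so (S)-13 should give (R)-15 with the same spatial arrangement. Two selectivities are needed. Site of metalation: the ring C–H between the two acetal oxygens and the allylic O–CH2 groups are less acidic, and keeping n-BuLi below the amount of 7 and letting the anion equilibrate at −20 °C should funnel everything to 14 before 13 is added. Site of ring opening: the bulk of the tertiary carbanion favours the CH2 carbon, and DMPU solvates lithium, which raises the nucleophilicity of 14 and suppresses lithium-assisted benzylic opening or isomerisation of the electron-rich aryl oxirane to an aldehyde. Because C4 is a thioacetal, no enolisable β-oxygenated ketone is ever exposed to the strong base, so elimination towards a chalcone is excluded.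

Step 9
Reactants: 15 (1R)-1-[4-(allyloxy)-3-methoxyphenyl]-2-{2-[2-(allyloxy)-4,6-bis(methoxymethoxy)-3-(3-methylbut-2-enyl)phenyl]-1,3-dithian-2-yl}ethanol
Product: 16 (1R)-1-(4-hydroxy-3-methoxyphenyl)-2-{2-[2-hydroxy-4,6-bis(methoxymethoxy)-3-(3-methylbut-2-enyl)phenyl]-1,3-dithian-2-yl}ethanol
Conditions: Pd(PPh3)4 (5 mol%), morpholine (6 equiv), THF, rt
Reagents that add atoms: none
Why: Tsuji–Trost deallylation: zerovalent palladium ionises both aryl allyl ethers to π-allylpalladium phenoxides and morpholine captures the allyl groups; the prenyl chain has no leaving group, and the acetals, the thioacetal and the carbinol are inert under these near-neutral conditions.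

Step 10
Reactants: 16 (1R)-1-(4-hydroxy-3-methoxyphenyl)-2-{2-[2-hydroxy-4,6-bis(methoxymethoxy)-3-(3-methylbut-2-enyl)phenyl]-1,3-dithian-2-yl}ethanol
Product: 17 4-[(1R)-1-hydroxy-2-{2-[2-hydroxy-4,6-bis(methoxymethoxy)-3-(3-methylbut-2-enyl)phenyl]-1,3-dithian-2-yl}ethyl]-2-methoxyphenyl acetate
Conditions: Ac2O (1.05 equiv), Et3N (1.5 equiv), CH2Cl2, −20 → 0 °C
Reagents that add atoms: acetic anhydride, CC(=O)OC(C)=O
Why: Chemoselective O-acylation: the guaiacol-type phenol of ring B is far more accessible than the ring-A phenol wedged between the prenyl chain and the quaternary dithiane carbon, and without an acyl-transfer catalyst it is more reactive than the hindered secondary alcohol; the acetate turns the para donor into an acceptor so that the benzylic carbinol should not ionise in step 11.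

Step 11
Reactants: 17 4-[(1R)-1-hydroxy-2-{2-[2-hydroxy-4,6-bis(methoxymethoxy)-3-(3-methylbut-2-enyl)phenyl]-1,3-dithian-2-yl}ethyl]-2-methoxyphenyl acetate
Product: 18 4-[(2S)-5,7-bis(methoxymethoxy)-8-(3-methylbut-2-enyl)spiro[chromane-4,2'-[1,3]dithian]-2-yl]-2-methoxyphenyl acetate
Conditions: PPh3 (1.5 equiv), DIAD (1.5 equiv), toluene, 0 °C → rt
Reagents that add atoms: none
Why: Intramolecular Mitsunobu etherification: the carbinol becomes an alkoxyphosphonium ion and is displaced by the neighbouring phenoxide in a 6-exo-tet SN2 closure, so the (R)-carbinol gives the (2S) configuration at O1–C2 by inversion; the only free phenol of ring A is the one next to the prenyl chain, which fixes the 8-prenyl constitution.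

Step 12
Reactants: 18 4-[(2S)-5,7-bis(methoxymethoxy)-8-(3-methylbut-2-enyl)spiro[chromane-4,2'-[1,3]dithian]-2-yl]-2-methoxyphenyl acetate
Product: 19 4-[(2S)-5,7-bis(methoxymethoxy)-8-(3-methylbut-2-enyl)-4-oxochroman-2-yl]-2-methoxyphenyl acetate
Conditions: MeI (10 equiv), CaCO3 (5 equiv), MeCN/H2O (4:1), 45 °C
Reagents that add atoms: water, O
Why: Alkylative thioacetal hydrolysis: S-methylation makes sulfur a leaving group, water adds to the thionium ion and CaCO3 keeps the medium near neutral, so the acetals, the acetate, the alkene and C2 (no enolisation, no ring opening) should survive.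

Step 13
Reactants: 19 4-[(2S)-5,7-bis(methoxymethoxy)-8-(3-methylbut-2-enyl)-4-oxochroman-2-yl]-2-methoxyphenyl acetate
Product: 20 (2S)-5,7-dihydroxy-2-(4-hydroxy-3-methoxyphenyl)-8-(3-methylbut-2-enyl)chroman-4-one
Conditions: 3 M HCl (aq.), MeOH, 40 °C
Reagents that add atoms: none
Why: Acid-catalysed methanolysis: the methoxymethyl ethers leave by transacetalisation to dimethoxymethane and the aryl acetate by transesterification; dilute acid at low temperature should spare the prenyl alkene, and C2 is not epimerised because ring opening of a flavanone needs base.

## Compound list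

1 | 2,4,6-trihydroxybenzaldehyde | O=Cc1c(O)cc(O)cc1O | starting material
2 | prenyl bromide (1-bromo-3-methylbut-2-ene) | CC(C)=CCBr | starting material
3 | 2,4,6-trihydroxy-3-(3-methylbut-2-enyl)benzaldehyde | CC(C)=CCc1c(O)cc(O)c(C=O)c1O | intermediate
4 | 2-hydroxy-4,6-bis(methoxymethoxy)-3-(3-methylbut-2-enyl)benzaldehyde | CC(C)=CCc1c(O)c(C=O)c(OCOC)cc1OCOC | intermediate
5 | 2-(allyloxy)-4,6-bis(methoxymethoxy)-3-(3-methylbut-2-enyl)benzaldehyde | CC(C)=CCc1c(OCC=C)c(C=O)c(OCOC)cc1OCOC | intermediate
6 | propane-1,3-dithiol | SCCCS | starting material
7 | 2-[2-(allyloxy)-4,6-bis(methoxymethoxy)-3-(3-methylbut-2-enyl)phenyl]-1,3-dithiane | CC(C)=CCc1c(OCC=C)c(C2SCCCS2)c(OCOC)cc1OCOC | intermediate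
8 | acetovanillone (1-(4-hydroxy-3-methoxyphenyl)ethanone) | CC(=O)c1ccc(O)c(OC)c1 | starting material
9 | 1-[4-(allyloxy)-3-methoxyphenyl]ethanone | CC(=O)c1ccc(OCC=C)c(OC)c1 | intermediate
10 | {1-[4-(allyloxy)-3-methoxyphenyl]ethenyloxy}trimethylsilane | C=C(O[Si](C)(C)C)c1ccc(OCC=C)c(OC)c1 | intermediate (not isolated)
11 | 2-chloro-1-[4-(allyloxy)-3-methoxyphenyl]ethanone | O=C(CCl)c1ccc(OCC=C)c(OC)c1 | intermediate
12 | (1S)-1-[4-(allyloxy)-3-methoxyphenyl]-2-chloroethanol | C=CCOc1ccc([C@H](O)CCl)cc1OC | intermediate (not isolated)
13 | (S)-2-[4-(allyloxy)-3-methoxyphenyl]oxirane | C=CCOc1ccc([C@H]2CO2)cc1OC | intermediate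
14 | 2-[2-(allyloxy)-4,6-bis(methoxymethoxy)-3-(3-methylbut-2-enyl)phenyl]-2-lithio-1,3-dithiane | [Li]C1(c2c(OCC=C)c(CC=C(C)C)c(OCOC)cc2OCOC)SCCCS1 | intermediate (not isolated)
15 | (1R)-1-[4-(allyloxy)-3-methoxyphenyl]-2-{2-[2-(allyloxy)-4,6-bis(methoxymethoxy)-3-(3-methylbut-2-enyl)phenyl]-1,3-dithian-2-yl}ethanol | C=CCOc1ccc([C@H](O)CC2(c3c(OCC=C)c(CC=C(C)C)c(OCOC)cc3OCOC)SCCCS2)cc1OC | intermediate
16 | (1R)-1-(4-hydroxy-3-methoxyphenyl)-2-{2-[2-hydroxy-4,6-bis(methoxymethoxy)-3-(3-methylbut-2-enyl)phenyl]-1,3-dithian-2-yl}ethanol | COc1cc([C@H](O)CC2(c3c(O)c(CC=C(C)C)c(OCOC)cc3OCOC)SCCCS2)ccc1O | intermediate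
17 | 4-[(1R)-1-hydroxy-2-{2-[2-hydroxy-4,6-bis(methoxymethoxy)-3-(3-methylbut-2-enyl)phenyl]-1,3-dithian-2-yl}ethyl]-2-methoxyphenyl acetate | CC(=O)Oc1ccc([C@H](O)CC2(c3c(O)c(CC=C(C)C)c(OCOC)cc3OCOC)SCCCS2)cc1OC | intermediate
18 | 4-[(2S)-5,7-bis(methoxymethoxy)-8-(3-methylbut-2-enyl)spiro[chromane-4,2'-[1,3]dithian]-2-yl]-2-methoxyphenyl acetate | CC(=O)Oc1ccc([C@@H]2CC3(SCCCS3)c3c(OCOC)cc(OCOC)c(CC=C(C)C)c3O2)cc1OC | intermediate
19 | 4-[(2S)-5,7-bis(methoxymethoxy)-8-(3-methylbut-2-enyl)-4-oxochroman-2-yl]-2-methoxyphenyl acetate | CC(=O)Oc1ccc([C@@H]2CC(=O)c3c(OCOC)cc(OCOC)c(CC=C(C)C)c3O2)cc1OC | intermediate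
20 | (2S)-5,7-dihydroxy-2-(4-hydroxy-3-methoxyphenyl)-8-(3-methylbut-2-enyl)chroman-4-one | COc1cc([C@@H]2CC(=O)c3c(O)cc(O)c(CC=C(C)C)c3O2)ccc1O | target

## Step count and least certain steps

Total: 13 steps. Longest linear sequence: 10 steps (steps 1–4 and 8–13); the ring-B branch (steps 5–7) joins at step 8.

Step 8 (key step). The most likely failure is that ring opening by the congested tertiary carbanion, flanked by two ortho oxygens, is too slow. Lithium-promoted isomerisation of the electron-rich aryl oxirane to an aldehyde, attack at the benzylic carbon, or proton transfer from an allylic O–CH2 group could then overtake the SN2 opening. The fallback replaces the oxirane by a primary iodide that can neither rearrange nor open at the benzylic carbon. It sets out from 12 (intercepted before the base treatment of step 7) and from 7, and returns at 15. Silylation of 12 (TBSCl, imidazole, DMF) would give (S)-tert-butyl{1-[4-(allyloxy)-3-methoxyphenyl]-2-chloroethoxy}dimethylsilane F1. Finkelstein exchange (NaI, butan-2-one, reflux) would give (S)-tert-butyl{1-[4-(allyloxy)-3-methoxyphenyl]-2-iodoethoxy}dimethylsilane F2. Alkylation of 14 (from 7 and n-BuLi in THF/DMPU, −78 °C) with F2 would give (R)-tert-butyl{1-[4-(allyloxy)-3-methoxyphenyl]-2-{2-[2-(allyloxy)-4,6-bis(methoxymethoxy)-3-(3-methylbut-2-enyl)phenyl]-1,3-dithian-2-yl}ethoxy}dimethylsilane F3. Desilylation (TBAF, THF, 0 °C) then gives 15.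

Step 4. The likely failure is loss of methoxymethyl groups by Lewis acid–thiol transacetalisation running alongside thioacetal formation at a hindered, electron-rich carbonyl. The fallback reverses the order of protection and thioacetalisation; it sets out from 5 and returns at 7. With BF3·OEt2 (2 equiv) and excess 6 in CH2Cl2 at −20 °C (Et3N quench), the dithiane is formed and both acetals are removed on purpose. This would give 2-[2-(allyloxy)-4,6-dihydroxy-3-(3-methylbut-2-enyl)phenyl]-1,3-dithiane F4. Its two phenols are then re-protected (MOMCl, i-Pr2NEt, CH2Cl2) to give 7. No site selectivity is needed because the third oxygen is already an allyl ether.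

Step 2 (with step 1). The likely failure is poor site selectivity between the two ortho hydroxyls, with protection of the 2-OH in place of the 6-OH, on top of over-alkylation in step 1. The fallback fixes the regiochemistry by mechanism; it sets out from 1 and returns at 4. Bis-protection of 1 (MOMCl, i-Pr2NEt) can give only one product by symmetry, 2-hydroxy-4,6-bis(methoxymethoxy)benzaldehyde F5. Tsuji–Trost O-alkylation with methyl 2-methylbut-3-en-2-yl carbonate and Pd(PPh3)4 (THF, 0 °C) would give the tertiary ether 2-[(2-methylbut-3-en-2-yl)oxy]-4,6-bis(methoxymethoxy)benzaldehyde F6. An aromatic Claisen rearrangement (toluene, 110 °C) moves the chain, with allylic transposition, to the only free ortho carbon and gives 4. The prenyl chain is thereby placed next to the one free hydroxyl.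

Step 11. With the acetate in place, ionisation should no longer be the main risk. The likely failure is elimination of the alkoxyphosphonium ion to a styrene, because substitution is slowed by the neighbouring quaternary thioacetal carbon and by the hindered phenol. The fallback unmasks the ketone before closing the ring, so the carbon next to the reacting chain is flat and the phenol is more acidic; it sets out from 17 and returns at 19. Hydrolysis of 17 (MeI, CaCO3, MeCN/H2O, 45 °C) would give 4-[(1R)-1-hydroxy-3-[2-hydroxy-4,6-bis(methoxymethoxy)-3-(3-methylbut-2-enyl)phenyl]-3-oxopropyl]-2-methoxyphenyl acetate F7. Mitsunobu closure (PPh3, DIAD, toluene, 0 °C) would give 19 directly. The cost is that a β-hydroxy ketone is exposed to the basic betaine, so dehydration is the process to watch in this variant.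

## Further compounds

F1 | step 8 | (S)-tert-butyl{1-[4-(allyloxy)-3-methoxyphenyl]-2-chloroethoxy}dimethylsilane | C=CCOc1ccc([C@H](O[Si](C)(C)C(C)(C)C)CCl)cc1OC
F2 | step 8 | (S)-tert-butyl{1-[4-(allyloxy)-3-methoxyphenyl]-2-iodoethoxy}dimethylsilane | C=CCOc1ccc([C@H](O[Si](C)(C)C(C)(C)C)CI)cc1OC
F3 | step 8 | (R)-tert-butyl{1-[4-(allyloxy)-3-methoxyphenyl]-2-{2-[2-(allyloxy)-4,6-bis(methoxymethoxy)-3-(3-methylbut-2-enyl)phenyl]-1,3-dithian-2-yl}ethoxy}dimethylsilane | C=CCOc1ccc([C@H](O[Si](C)(C)C(C)(C)C)CC2(c3c(OCC=C)c(CC=C(C)C)c(OCOC)cc3OCOC)SCCCS2)cc1OC
F4 | step 4 | 2-[2-(allyloxy)-4,6-dihydroxy-3-(3-methylbut-2-enyl)phenyl]-1,3-dithiane | CC(C)=CCc1c(OCC=C)c(C2SCCCS2)c(O)cc1O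
F5 | step 2 | 2-hydroxy-4,6-bis(methoxymethoxy)benzaldehyde | O=Cc1c(O)cc(OCOC)cc1OCOC
F6 | step 2 | 2-[(2-methylbut-3-en-2-yl)oxy]-4,6-bis(methoxymethoxy)benzaldehyde | C=CC(C)(C)Oc1cc(OCOC)cc(OCOC)c1C=O
F7 | step 11 | 4-[(1R)-1-hydroxy-3-[2-hydroxy-4,6-bis(methoxymethoxy)-3-(3-methylbut-2-enyl)phenyl]-3-oxopropyl]-2-methoxyphenyl acetate | CC(=O)Oc1ccc([C@H](O)CC(=O)c2c(O)c(CC=C(C)C)c(OCOC)cc2OCOC)cc1OC
A1 | alternative 1 | 5,7-bis(tert-butyldimethylsilyloxy)-2-[4-(tert-butyldimethylsilyloxy)-3-methoxyphenyl]-4-methylene-8-(3-methylbut-2-enyl)-4H-1,3-benzodioxine | C=C1OC(c2ccc(O[Si](C)(C)C(C)(C)C)c(OC)c2)Oc2c(CC=C(C)C)c(O[Si](C)(C)C(C)(C)C)cc(O[Si](C)(C)C(C)(C)C)c21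
A2 | alternative 1 | (2S)-5,7-bis(tert-butyldimethylsilyloxy)-2-[4-(tert-butyldimethylsilyloxy)-3-methoxyphenyl]-8-(3-methylbut-2-enyl)chroman-4-one | COc1cc([C@@H]2CC(=O)c3c(O[Si](C)(C)C(C)(C)C)cc(O[Si](C)(C)C(C)(C)C)c(CC=C(C)C)c3O2)ccc1O[Si](C)(C)C(C)(C)C
A3 | alternative 2 | 3,5-bis(methoxymethoxy)-2-(3-methylbut-2-enyl)phenol | CC(C)=CCc1c(O)cc(OCOC)cc1OCOC
A4 | alternative 2 | (E)-3-[3-methoxy-4-(methoxymethoxy)phenyl]prop-2-enyl methyl carbonate | COC(=O)OC/C=C/c1ccc(OCOC)c(OC)c1
A5 | alternative 2 | (S)-1-{1-[3-methoxy-4-(methoxymethoxy)phenyl]prop-2-enyloxy}-3,5-bis(methoxymethoxy)-2-(3-methylbut-2-enyl)benzene | C=C[C@H](Oc1cc(OCOC)cc(OCOC)c1CC=C(C)C)c1ccc(OCOC)c(OC)c1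
A6 | alternative 3 | 5,7-bis(methoxymethoxy)-8-(3-methylbut-2-enyl)-4H-chromen-4-one | CC(C)=CCc1c(OCOC)cc(OCOC)c2c(=O)ccoc12
A7 | alternative 3 | [3-methoxy-4-(methoxymethoxy)phenyl]boronic acid | COCOc1ccc(B(O)O)cc1OC
A8 | alternative 3 | (2S)-2-[3-methoxy-4-(methoxymethoxy)phenyl]-5,7-bis(methoxymethoxy)-8-(3-methylbut-2-enyl)chroman-4-one | COCOc1ccc([C@@H]2CC(=O)c3c(OCOC)cc(OCOC)c(CC=C(C)C)c3O2)cc1OC
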